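The rate constants are made up; the rest is arithmetic.

The pool quotient of this flask is 1.03, and on it we choose whether the next run gets more reagent or a faster transfer.

    reagent in the reaction phase ⇌ reagent in the second phase, rate k1*([reagent in the reaction phase] - [reagent in the second phase]/K1) per volume of the first phase (K1 = 1.6, k1 = 0.027 /s)
    substrate + reagent in the reaction phase ⇌ product (K2 = 64 /M, k2 = 0.011 /M/s)
    substrate ⇌ dormant form (K3 = 0.56, k3 = 0.0019 /s)

substrate 0.045 M; reagent in the second phase 3.00 equiv; time 3.0 h; volume of the second phase over the first 0.50

- in the second phase: reagent in the second phase; everything else is in the first
- charges count per volume of the first phase; a concentration in a rate is the amount of a species over the volume of its own phase; every rate counts per litre of the first phase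
- run time (flask): 3.0 h

- blue: doubling the amount of reagent in the second phase, all else as stated
- ochre: doubling the transfer coefficient of step 1, all else as stated

1. amount of product at 3.0 h, in percent of the substrate charged
2. the change that raises the amount of product at 3.0 h, in percent of the substrate charged most ("none" if none brings more than 2 percentage points) (blue / ochre / none)
3. amount of product at 3.0 h, in percent of the substrate charged, after blue

First, the clocks. The natural logarithm of two over the transfer coefficient gives a forward transfer half-life of 25.7 s, substrate and dormant form relax with a half-life of 2.18 min, and the forward rate of the addition step alone, at charged concentrations, gives reagent in the reaction phase a half-life of 0.39 h. Each is shorter than the run of 3.0 h, so we reckon on thermodynamic rather than kinetic control.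

Dividing the forward rate of the addition step by its backward rate and setting the ratio to one removes time. Unconverted substrate divides between free and dormant as one to 0.56, and unconsumed reagent divides between the phases as one to 1.6 times 0.50. The converted fraction, divided by the fraction of substrate left and by the equivalents of reagent left, then equals the pool quotient: the equilibrium constant of the addition step times the substrate charge, over one plus 0.56 and over one plus that phase term.

At 3.00 equiv this gives us 70.2 %. Doubled equivalents leave the quotient as it is and give 84.1 %. The transfer coefficient does not enter the quotient, so we choose to charge more reagent.

The forecast gives 70.1 % (68.5 % to 71 %), then 84.1 % (83 % to 85 %) and chooses blue, holding that “3 h is essentially at full equilibrium”.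

The flask gives 70.1 %, and 84.1 % after blue, a gain of 14 percentage points against 0 points for ochre. Product stood at 68.0 % after 1.50 h and 70.2 % after 30.0 h. Read back from the flask's yield, the quotient is 1.02, a reading beside our 1.03.

For a neighbour flask with 0.018 M of substrate and the same equivalents, the quotient falls to 0.410, which gives 50.6 %. The computed neighbour gives 49.8 %.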